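The amounts first: when the fast rise ended in the north-east flask, G stood at 54.0% of the J charged, read as the mean of the readings at 40.0 min and 60.0 min, and the remaining 46.0% was not in G. My decision on the next step hung on that remainder: was it J waiting beside a dead catalyst, or J lost by other routes while D worked?

all flasks: J 0.11 M; D 16 mM
- north-east: temperature 50 °C; the very flask that is asked about, followed so far
- east: temperature 45 °C; run made earlier
- flask: temperature 50 °C; time 6.0 h

- north-east (time / min: G / %): 15.0: 33.5; 25.0: 51.3; 40.0: 54.0; 60.0: 53.9; 90.0: 54.8; 150: 58.5; 240: 60.2
- east (time / min: G / %): 15.0: 21.3; 25.0: 35.0; 40.0: 50.7; 60.0: 54.3; 90.0: 56.3; 150: 55.0; 240: 57.2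

(each reading ± 1 percentage point)

- G, in percent of the J first charged, at 6.0 h
- the option that brings most further G ("none" if no option brings more than 2 percentage points) (spring / summer / autumn / midnight / none)
- G present, with what was taken out counted in, in percent of the J first charged, after spring
- G present, with what was taken out counted in, in percent of the J first charged, after midnight

- spring: change nothing and wait 12 h more
- summer: at 6.0 h take out 90% of the G then present, then wait 12 h
- autumn: at 6.0 h raise the temperature by 20 K, then wait 12 h
- midnight: at 6.0 h add D, 100% of the amount charged, then wait 12 h

I replaced the curved rise by its mean. Over one stretch of time, G forms at a mean rate and J leaves by other routes at another, so the times cancel. This gives the capture ratio ρ, the mean rate of G over the mean rate of other loss of J, read as G at the stop over the remainder: 1.17. The east flask reads 1.19 at 60.0 min, although its rise over the first 25.0 min was slower, 0.0140 /min of the charge against 0.0205 /min.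

A fixed count of turnovers per D would also stop both flasks at one G, so the readings do not part the two views. I committed to the race, with J as the limiting reagent, so that midnight brings what spring brings. The creep after the stop read 3.10 × 10⁻⁴ /min in the north-east flask and 1.61 × 10⁻⁴ /min in the east flask. The north-east flask is the warmer one, and its creep read 1.93 times that of the east flask, a ratio that carries the scatter of the readings, so I chose autumn. Extending the creep from the last reading, I expected 63.9% at 6.0 h.

The forecast gave 63% now, 78% after spring and 97% after midnight and chose midnight, holding that the stop “suggests the catalyst dies after a fixed turnover count”.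

The asked flask gives 62.6% at 6.0 h, 70.4% after spring and 70.4% after midnight. Spring, summer and midnight each bring 7.7 percentage points, autumn brings 11 points, and the best option is autumn. At 36.0 min that flask held J 0%, with D at 95.9% of the catalyst.

    2 Z ⇌ X, settled at all times (K = 140 /M, ΔH = −32.0 kJ/mol)
    Z → D + G (k = 0.0110 /s, Ea = 93.0 kJ/mol)
    Q ⇌ Z (K = 0.470, k = 1.40 /s, Ea = 65.0 kJ/mol, ΔH = −50.0 kJ/mol)
    2 J → L (k = 0.00790 /M/s, Ea = 71.0 kJ/mol)
    J ⇌ E (K = 22.0, k = 6.20 × 10⁻⁴ /s, Ea = 95.0 kJ/mol, ΔH = −5.00 kJ/mol)
    J + D → Q (k = 14.0 /M/s, Ea = 54.0 kJ/mol)
    (constants at 50 °C)

The capture ratio ρ, read as 1.17 at the stop in the north-east flask, stands at 1.68 in the asked flask at 6.0 h, taken as G over the rest of the charge. The neighbouring flask changes one setting, D at 0.027 M instead of 16 mM, a factor of 1.69. Multiplying the ratio by that factor gives 2.84, which means G at 74.0% of the J charged. The neighbouring flask holds G 74.4% at 360 min, beside E 7.86% and L 17.7%.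

(Readings and results were generated by integration for an exercise.)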